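**Plan**

- Retrosynthesis: demethylate last; open both pyranone rings at O1–C8a and O1''–C8a'' (SNAr); detach both A rings at C4–C4a and C4''–C4a'' (aryl transfer to acyl groups); replace O1 and O1'' by two doubly bonded carbons, which ties C2 and C2'' into a cyclohexene; cut C2–C3 and C2''–C3'' by retro-[4+2].
- Enabling feature: the meso tetrad C2–C3–C3''–C2'' lies on the succinyl chain C4–C3–C3''–C4''. These six carbons are the sp3 edge and the two carbonyls of an all-cis 3,6-diarylcyclohex-4-ene-1,2-dicarboxylic anhydride, whose alkene carbons stand where O1 and O1'' belong.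
- Forward order: the diene chain is joined by olefination; the temporary cyclohexene arises first (Diels–Alder); the anhydride becomes the two A-ring ketones by way of a bis-Weinreb amide and an aryllithium; the carbocycle is cut by ozonolysis and carbon is exchanged for oxygen by Baeyer–Villiger oxidation; both pyranone rings (rings C) then close together; the phenols are freed.
- Stereochemistry: all four centres come from the single cycloaddition (E,E diene, Z dienophile, endo) and are carried on with retention. The all-cis array becomes 2,3-trans and 2'',3''-trans once C4 and C4'' change from substituents into ring atoms.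

Key step: step 2

Remark: flavonoid locants are used (unit 1: O1, C2, C3, C4, C4a, C8a; unit 2 doubly primed). The target SMILES is the achiral meso (2R,3S,2''S,3''R) isomer, so no absolute stereocontrol is needed; symmetric intermediates are meso and 6 is racemic.

**Route**

Step 1
Reactants: 1 (E)-4-methoxycinnamaldehyde; 2 diethyl (4-methoxybenzyl)phosphonate
Product: 3 (1E,3E)-1,4-bis(4-methoxyphenyl)buta-1,3-diene
Conditions: KOtBu, THF, 0 °C to rt; crystallisation
Reagents that add atoms: none
Why: Horner–Wadsworth–Emmons olefination of an enal with a semi-stabilised benzylic phosphonate anion equilibrates before elimination and should give the new alkene E, the existing E alkene being untouched.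

Step 2
Reactants: 3 (1E,3E)-1,4-bis(4-methoxyphenyl)buta-1,3-diene; 4 maleic anhydride
Product: 5 all-cis 4,7-bis(4-methoxyphenyl)-3a,4,7,7a-tetrahydro-2-benzofuran-1,3-dione (meso; both aryl groups and both carbonyl carbons on one face of the cyclohexene)
Conditions: xylenes, 140 °C, N2; product crystallises on cooling
Reagents that add atoms: none
Why: This is a concerted, thermally allowed suprafacial–suprafacial Diels–Alder cycloaddition, the direct counterpart of the classical addition of maleic anhydride to (E,E)-1,4-diphenylbutadiene. The only ring closed is the cyclohexene, by [4+2] closure, with both new σ bonds (the future C2–C3 and C2''–C3'') made in one event. The two aryl-bearing centres are cis because both E termini of the diene rotate suprafacially, the two carbonyl-bearing centres are cis because the Z geometry of the dienophile is conserved, and the endo transition state, with the anhydride carbonyls under the diene π system, places all four substituents on one face. The step needs endo over exo selectivity and nothing else: the normal-demand pairing of the electron-rich dianisyl diene with the cyclic electron-poor dienophile should favour the endo mode kinetically, the adduct should not revert at this temperature, and the mirror plane common to both partners makes the adduct meso, as the target is.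

Step 3
Reactants: 5 all-cis 4,7-bis(4-methoxyphenyl)-3a,4,7,7a-tetrahydro-2-benzofuran-1,3-dione
Product: 7 all-cis N1,N2-dimethoxy-N1,N2-dimethyl-3,6-bis(4-methoxyphenyl)cyclohex-4-ene-1,2-dicarboxamide, via amide acid 6 (not isolated)
Conditions: MeNH(OMe)·HCl (2.4 equiv), iPr2NEt, CH2Cl2, 0 °C to rt; then EDC·HCl, HOBt (cat.), rt
Reagents that add atoms: N,O-dimethylhydroxylamine hydrochloride, CNOC.Cl
Why: aminolysis of the cyclic anhydride followed by carbodiimide amide coupling of the liberated carboxylic acid with a second equivalent of the amine is standard acyl substitution, touches no stereocentre, and its weakly basic conditions should leave the cis carbonyls unepimerised.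

Step 4
Reactants: 7 all-cis N1,N2-dimethoxy-N1,N2-dimethyl-3,6-bis(4-methoxyphenyl)cyclohex-4-ene-1,2-dicarboxamide; 8 4-bromo-3-fluoroanisole
Product: 10 all-cis [3,6-bis(4-methoxyphenyl)cyclohex-4-ene-1,2-diyl]bis[(2-fluoro-4-methoxyphenyl)methanone], via aryllithium 9 (not isolated)
Conditions: 8 (2.6 equiv), nBuLi (2.5 equiv), THF, −78 °C, 30 min; then 7 (1 equiv) in THF, −78 °C; AcOH, −78 °C, then H2O
Reagents that add atoms: 4-bromo-3-fluoroanisole (second equivalent of 8), COc1ccc(Br)c(F)c1
Why: Weinreb ketone synthesis run at both amides of one substrate, so that 10 carries two aryl groups drawn from two molar equivalents of 8: bromine–lithium exchange at −78 °C outruns ring deprotonation and gives an ortho-fluoroaryllithium that should not lose LiF to an aryne below about −60 °C, each N-methoxy-N-methylamide takes up one aryllithium as a lithium-chelated tetrahedral adduct that collapses to the ketone only after the cold acetic acid quench, and over-addition is thereby excluded.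

Step 5
Reactants: 10 all-cis [3,6-bis(4-methoxyphenyl)cyclohex-4-ene-1,2-diyl]bis[(2-fluoro-4-methoxyphenyl)methanone]
Product: 12 meso-(2R,3R,4S,5S)-3,4-bis(2-fluoro-4-methoxybenzoyl)-2,5-bis(4-methoxyphenyl)hexanedial, via ozonide 11 (not isolated)
Conditions: O3, CH2Cl2, −78 °C (Sudan Red 7B end point); then PPh3, −78 °C to rt; used crude
Reagents that add atoms: ozone, [O-][O+]=O
Why: ozonolysis with reductive work-up, in which the isolated cis alkene, open on the face opposite the four substituents, should react far faster than the anisyl rings, and neutral phosphine reduction of the ozonide should leave the enolisable α-aryl aldehyde centres (future C2 and C2'') unchanged.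

Step 6
Reactants: 12 meso-(2R,3R,4S,5S)-3,4-bis(2-fluoro-4-methoxybenzoyl)-2,5-bis(4-methoxyphenyl)hexanedial
Product: 13 meso-(1R,2S,3R,4S)-2,3-bis(2-fluoro-4-methoxybenzoyl)-1,4-bis(4-methoxyphenyl)butane-1,4-diyl diformate
Conditions: mCPBA (2.5 equiv), Na2HPO4, CH2Cl2, 0 °C to rt
Reagents that add atoms: meta-chloroperoxybenzoic acid, O=C(OO)c1cccc(Cl)c1
Why: Baeyer–Villiger oxidation of an α-branched α-aryl aldehyde, in which the secondary 4-methoxybenzylic carbon of the Criegee adduct should migrate in preference to hydride and with retention, so that each formyl-bearing centre becomes the O-bearing C2 or C2'' centre; the congested aryl ketones should add peracid much more slowly, and the buffer guards against acid-induced enolisation and ionisation.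

Step 7
Reactants: 13 meso-(1R,2S,3R,4S)-2,3-bis(2-fluoro-4-methoxybenzoyl)-1,4-bis(4-methoxyphenyl)butane-1,4-diyl diformate
Product: 14 meso-(1R,2S,3R,4S)-2,3-bis(2-fluoro-4-methoxybenzoyl)-1,4-bis(4-methoxyphenyl)butane-1,4-diol
Conditions: KHCO3 (cat.), MeOH–THF, 0 °C
Reagents that add atoms: none
Why: base-catalysed transesterification (methanolysis) of formate esters should be much faster than enolisation of the ketones under bicarbonate, so the alcohols are released by acyl–oxygen cleavage without β-elimination and without breaking the C–O bonds at the stereocentres.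

Step 8
Reactants: 14 meso-(1R,2S,3R,4S)-2,3-bis(2-fluoro-4-methoxybenzoyl)-1,4-bis(4-methoxyphenyl)butane-1,4-diol
Product: 15 meso-(2R,3S,2''S,3''R)-7,7'',4',4'''-tetramethoxy-3,3''-biflavanone [7,7'-dimethoxy-2,2'-bis(4-methoxyphenyl)-3,3'-bichromane-4,4'-dione]
Conditions: NaH (2.05 equiv), THF–DMF, 0 °C to rt
Reagents that add atoms: none
Why: twofold intramolecular SNAr (addition–elimination through a Meisenheimer adduct, the known closure of chroman-4-ones from β-hydroxy 2-fluoroaryl ketones), in which each alkoxide attacks the fluorine-bearing carbon ortho to its β-carbonyl through a six-membered transition state; C2 and C2'' are not touched, the base is consumed as NaF, and the former cis carbonyl becomes ring atom C4 so that each ring is formed 2,3-trans, which is also the thermodynamic arrangement should C3 enolise.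

Step 9
Reactants: 15 meso-(2R,3S,2''S,3''R)-7,7'',4',4'''-tetramethoxy-3,3''-biflavanone
Product: 16 meso-(2R,3S,2''S,3''R)-7,7'',4',4'''-tetrahydroxy-3,3''-biflavanone [7,7'-dihydroxy-2,2'-bis(4-hydroxyphenyl)-3,3'-bichromane-4,4'-dione]
Conditions: BBr3 (10 equiv), CH2Cl2, −78 °C to 0 °C; MeOH, then H2O
Reagents that add atoms: none
Why: Lewis acid cleavage of aryl methyl ethers, standard for methoxyflavanones; boron complexation of the 4'-oxygens removes their donor power, so the benzylic C2–O1 bonds should not ionise and the four stereocentres should be kept.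

**Compound list**

1 | (E)-4-methoxycinnamaldehyde | COc1ccc(/C=C/C=O)cc1 | starting material
2 | diethyl (4-methoxybenzyl)phosphonate | CCOP(=O)(Cc1ccc(OC)cc1)OCC | starting material
3 | (1E,3E)-1,4-bis(4-methoxyphenyl)buta-1,3-diene | COc1ccc(/C=C/C=C/c2ccc(OC)cc2)cc1 | intermediate
4 | maleic anhydride | O=C1C=CC(=O)O1 | starting material
5 | all-cis 4,7-bis(4-methoxyphenyl)-3a,4,7,7a-tetrahydro-2-benzofuran-1,3-dione (meso) | O=C1OC(=O)[C@H]2[C@@H]1[C@@H](c1ccc(OC)cc1)C=C[C@H]2c1ccc(OC)cc1 | intermediate
6 | all-cis 6-[methoxy(methyl)carbamoyl]-2,5-bis(4-methoxyphenyl)cyclohex-3-ene-1-carboxylic acid (racemic, one enantiomer drawn) | OC(=O)[C@H]1[C@@H](C(=O)N(C)OC)[C@@H](c2ccc(OC)cc2)C=C[C@H]1c1ccc(OC)cc1 | intermediate (not isolated)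
7 | all-cis N1,N2-dimethoxy-N1,N2-dimethyl-3,6-bis(4-methoxyphenyl)cyclohex-4-ene-1,2-dicarboxamide (meso) | CON(C)C(=O)[C@H]1[C@@H](C(=O)N(C)OC)[C@@H](c2ccc(OC)cc2)C=C[C@H]1c1ccc(OC)cc1 | intermediate
8 | 4-bromo-3-fluoroanisole | COc1ccc(Br)c(F)c1 | starting material
9 | (2-fluoro-4-methoxyphenyl)lithium | COc1ccc([Li])c(F)c1 | intermediate (not isolated)
10 | all-cis [3,6-bis(4-methoxyphenyl)cyclohex-4-ene-1,2-diyl]bis[(2-fluoro-4-methoxyphenyl)methanone] (meso) | O=C(c1ccc(OC)cc1F)[C@H]1[C@@H](C(=O)c2ccc(OC)cc2F)[C@@H](c2ccc(OC)cc2)C=C[C@H]1c1ccc(OC)cc1 | intermediate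
11 | 3,4-bis(2-fluoro-4-methoxybenzoyl)-2,5-bis(4-methoxyphenyl)-7,8,9-trioxabicyclo[4.2.1]nonane (secondary ozonide; four carbon substituents all cis, acetal carbons as formed) | O=C(c1ccc(OC)cc1F)[C@H]1[C@@H](C(=O)c2ccc(OC)cc2F)[C@@H](c2ccc(OC)cc2)C2OOC(O2)[C@H]1c1ccc(OC)cc1 | intermediate (not isolated)
12 | meso-(2R,3R,4S,5S)-3,4-bis(2-fluoro-4-methoxybenzoyl)-2,5-bis(4-methoxyphenyl)hexanedial | O=C[C@H](c1ccc(OC)cc1)[C@H](C(=O)c1ccc(OC)cc1F)[C@H](C(=O)c1ccc(OC)cc1F)[C@H](c1ccc(OC)cc1)C=O | intermediate
13 | meso-(1R,2S,3R,4S)-2,3-bis(2-fluoro-4-methoxybenzoyl)-1,4-bis(4-methoxyphenyl)butane-1,4-diyl diformate | O=CO[C@H](c1ccc(OC)cc1)[C@H](C(=O)c1ccc(OC)cc1F)[C@H](C(=O)c1ccc(OC)cc1F)[C@H](c1ccc(OC)cc1)OC=O | intermediate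
14 | meso-(1R,2S,3R,4S)-2,3-bis(2-fluoro-4-methoxybenzoyl)-1,4-bis(4-methoxyphenyl)butane-1,4-diol | O[C@H](c1ccc(OC)cc1)[C@H](C(=O)c1ccc(OC)cc1F)[C@H](C(=O)c1ccc(OC)cc1F)[C@H](c1ccc(OC)cc1)O | intermediate
15 | meso-(2R,3S,2''S,3''R)-7,7'',4',4'''-tetramethoxy-3,3''-biflavanone | O=C1c2ccc(OC)cc2O[C@H](c2ccc(OC)cc2)[C@H]1[C@@H]1C(=O)c2ccc(OC)cc2O[C@H]1c1ccc(OC)cc1 | intermediate
16 | meso-(2R,3S,2''S,3''R)-7,7'',4',4'''-tetrahydroxy-3,3''-biflavanone (CNP0231820.1) | O=C1c2ccc(O)cc2O[C@H](c2ccc(O)cc2)[C@H]1[C@@H]1C(=O)c2ccc(O)cc2O[C@H]1c1ccc(O)cc1 | target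

**Step count and risks**

Total: 9 steps. Longest linear sequence: 9 steps (1 to 16).

Steps most likely to fail, in order of risk:

Step 6. Hydride may migrate instead of carbon in the Criegee adduct, which would oxidise the formyl groups to carboxylic acids, and slow peracid addition at the congested aldehydes would give time for enolisation. The fallback sets out from 12 and makes the migrating choice unambiguous by going through methyl ketones. MeTi(OiPr)3 (THF, −40 to 0 °C) should add methyl to the two aldehydes only, giving 4,5-bis(2-fluoro-4-methoxybenzoyl)-3,6-bis(4-methoxyphenyl)octane-2,7-diol F1. Dess–Martin periodinane then gives 4,5-bis(2-fluoro-4-methoxybenzoyl)-3,6-bis(4-methoxyphenyl)octane-2,7-dione F2. Baeyer–Villiger oxidation with buffered mCPBA, where the secondary 4-methoxybenzylic carbon competes only with methyl, gives 2,3-bis(2-fluoro-4-methoxybenzoyl)-1,4-bis(4-methoxyphenyl)butane-1,4-diyl diacetate F3. Methanolysis (K2CO3, MeOH, 0 °C) returns to the route at 14.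

Step 8. Retro-aldol fragmentation of the β-alkoxy ketone, or base-induced dehydration, may outrun ring closure. The fallback sets out from 14 and removes the aldol relationship before cyclisation. NaBH4 (MeOH, 0 °C) reduces both ketones to 2,3-bis[(2-fluoro-4-methoxyphenyl)(hydroxy)methyl]-1,4-bis(4-methoxyphenyl)butane-1,4-diol F4. KOtBu in DMSO at 80 to 100 °C then closes both rings by alkoxide SNAr on the unactivated fluoroarenes; only the six-membered closure is geometrically reasonable. This gives 7,7'-dimethoxy-2,2'-bis(4-methoxyphenyl)-3,3'-bichromane-4,4'-diol F5. Dess–Martin oxidation of the two benzylic carbinols returns to the route at 15.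

Step 4. The second amide may resist aryl transfer because it is shielded by the neighbouring lithium chelate, or the aryllithium may act as a base at the α-carbons, and warming to force the addition would destroy the reagent by loss of LiF. The fallback sets out from 5 and uses aldehydes as the less hindered electrophiles. LiAlH4 (THF, 0 °C to reflux) gives all-cis [3,6-bis(4-methoxyphenyl)cyclohex-4-ene-1,2-diyl]dimethanol F6. Swern oxidation gives all-cis 3,6-bis(4-methoxyphenyl)cyclohex-4-ene-1,2-dicarbaldehyde F7. Addition of two equivalents of 9 (THF, −78 °C) gives all-cis [3,6-bis(4-methoxyphenyl)cyclohex-4-ene-1,2-diyl]bis[(2-fluoro-4-methoxyphenyl)methanol] F8. Dess–Martin oxidation returns to the route at 10.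

**Further compounds**

F1 | step 6 | 4,5-bis(2-fluoro-4-methoxybenzoyl)-3,6-bis(4-methoxyphenyl)octane-2,7-diol (carbinol centres as formed) | CC(O)[C@H](c1ccc(OC)cc1)[C@H](C(=O)c1ccc(OC)cc1F)[C@H](C(=O)c1ccc(OC)cc1F)[C@H](c1ccc(OC)cc1)C(C)O
F2 | step 6 | 4,5-bis(2-fluoro-4-methoxybenzoyl)-3,6-bis(4-methoxyphenyl)octane-2,7-dione | CC(=O)[C@H](c1ccc(OC)cc1)[C@H](C(=O)c1ccc(OC)cc1F)[C@H](C(=O)c1ccc(OC)cc1F)[C@H](c1ccc(OC)cc1)C(C)=O
F3 | step 6 | 2,3-bis(2-fluoro-4-methoxybenzoyl)-1,4-bis(4-methoxyphenyl)butane-1,4-diyl diacetate | CC(=O)O[C@H](c1ccc(OC)cc1)[C@H](C(=O)c1ccc(OC)cc1F)[C@H](C(=O)c1ccc(OC)cc1F)[C@H](c1ccc(OC)cc1)OC(C)=O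
F4 | step 8 | 2,3-bis[(2-fluoro-4-methoxyphenyl)(hydroxy)methyl]-1,4-bis(4-methoxyphenyl)butane-1,4-diol (new carbinol centres as formed) | O[C@H](c1ccc(OC)cc1)[C@H](C(O)c1ccc(OC)cc1F)[C@H](C(O)c1ccc(OC)cc1F)[C@H](c1ccc(OC)cc1)O
F5 | step 8 | 7,7'-dimethoxy-2,2'-bis(4-methoxyphenyl)-3,3'-bichromane-4,4'-diol (C4 centres as formed) | OC1c2ccc(OC)cc2O[C@H](c2ccc(OC)cc2)[C@H]1[C@@H]1C(O)c2ccc(OC)cc2O[C@H]1c1ccc(OC)cc1
F6 | step 4 | all-cis [3,6-bis(4-methoxyphenyl)cyclohex-4-ene-1,2-diyl]dimethanol | OC[C@H]1[C@@H](CO)[C@@H](c2ccc(OC)cc2)C=C[C@H]1c1ccc(OC)cc1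
F7 | step 4 | all-cis 3,6-bis(4-methoxyphenyl)cyclohex-4-ene-1,2-dicarbaldehyde | O=C[C@H]1[C@@H](C=O)[C@@H](c2ccc(OC)cc2)C=C[C@H]1c1ccc(OC)cc1
F8 | step 4 | all-cis [3,6-bis(4-methoxyphenyl)cyclohex-4-ene-1,2-diyl]bis[(2-fluoro-4-methoxyphenyl)methanol] (carbinol centres as formed) | OC(c1ccc(OC)cc1F)[C@H]1[C@@H](C(O)c2ccc(OC)cc2F)[C@@H](c2ccc(OC)cc2)C=C[C@H]1c1ccc(OC)cc1
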